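The numbers in the tables stem from a simulated flask for an exercise, noise included.

The easy step comes first: the target in this flask reads 33.5% at 1.67 d, its highest reading, and 15.5% at 6.00 d, so it forms and then goes.

| setting | elm | flask |
|---|---|---|
| starting material | 0.12 M | 0.12 M |
| protic impurity | 6 mM | 6.00 mM |
| remark | the very flask that is asked about, followed so far |  |
| time |  | 6.0 d |

- elm (time / d: target / %): 0.500: 23.3; 0.833: 30.8; 1.04: 31.3; 1.67: 33.5; 2.50: 27.9; 4.00: 23.2; 6.00: 15.5

(scatter of a reading: 1 percentage point)

- eta: change nothing and wait 12 d more
- gamma: at 6.0 d take out 90% of the target then present, then wait 12 d
- alpha: at 6.0 d add starting material, 50.0% of the amount charged, then wait 12 d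

- target, in percent of the starting material first charged, at 6.0 d
- what to do for the largest gain in target; "none" if nothing gains more than 2 percentage points (eta / gamma / alpha / none)
- target present, with what was taken out counted in, in percent of the starting material first charged, after eta
- target present, with what was taken out counted in, in percent of the starting material first charged, after gamma

- target that was removed still counts
- what may be going on: starting material <-> isomer of the product; starting material + protic impurity -> quenched substrate; starting material <-> target
- additions bring no volume worth counting

I build the flask one process at a time. With starting material ⇌ target by itself, the target reaches a level and stays there, so over any wait the survival of target stands at one; that step gives the rise, but not the fall.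

Next I add the step from starting material to the isomer of the product, which makes this kinetic against thermodynamic control. Target and starting material now drain together as one pool, and I take that pool to fall by a fixed fraction per day, the decay constant λ. The readings at 2.50 d and 6.00 d give 0.168 d⁻¹. I go round once more: this λ carries the 4.00 d reading forward to 6.00 d, and the mean of that with the last reading gives y, the target now, as 16.0%. Putting y back in gives λ = 0.158 d⁻¹. Over 12 d that makes 0.150, the survival factor f, the share of the pool at the start of a wait that still stands at its end.

Last comes the protic impurity. It can take 5.00% of the charge, less than the 18 percentage points the target has lost since its highest reading, so I leave f as it is.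

Eta then leaves y·f = 2.40%. Gamma banks 90% of y, and I reckon that the smaller pool left behind ends under y·f, so I put its gain below 0.8 points, less than 2 points. For alpha I treat the addition as a fresh charge of 50.0% size, which gives 5.50%, less than y. My choice is none.

The forecast gives 16% (14.5% to 17.5%), 4% after eta and 16.5% after gamma, and picks gamma: “Harvesting wins.” My eta figure lies below its 4%, and we differ on the choice.

    starting material ⇌ isomer of the product (K = 140, k = 2.40 × 10⁻⁴ min⁻¹)
    starting material + protic impurity → quenched substrate (k = 0.100 M⁻¹ min⁻¹)
    starting material ⇌ target (K = 0.930, k = 5.90 × 10⁻⁴ min⁻¹)

This flask holds 17.2% target at 6.0 d, and the answer is none: against that, eta changes −14 points, gamma −0.13 points and alpha −11 points. Gamma ends at 17.1% against the forecast's 16.5%; that forecast figure stands 0.5 points above its own 16%, less than 2 points, and on the choice we part. At 6.00 d starting material goes to the isomer of the product at 0.41 of the forward rate at which it makes target, and eta keeps 0.170 of the target against f = 0.150. The neighbour flask, left until 2.5 d, holds 29.8% target, and λ carries that to 17.1% at 6.0 d.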